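**Plan**

Ring A is the 3-hydroxy-5-methoxyphenyl ring bridged at C2 (between C3–OH and the ethylene chain on C1); ring B is the one bridged at C4 (between C3–OH and C5–OMe).
The retrosynthesis cuts the CH2–C4(ring B) bond first, then the C2(ring A)–CH2 bond (a formyl carbon), then the aryl–CH2CH2 bond of the bibenzyl, so both halves come from one monomer, mono-MOM gigantol 5.
Enabling feature: ring A has a free OH on C3 next to the bridging CH2 on C2, i.e. a latent o-quinone methide (C3=O, C2=CH2); the bridging carbon C4 of ring B lies between the oxygen-bearing carbons C3 and C5, the one site of cooperative ortho-metalation.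
Forward: styrene 2 and bromophenol 3 are joined by hydroboration/B-alkyl Suzuki coupling to 5, which diverges to the ring B donor 6 (MOM ether) and the ring A acceptor 11 (ortho-formylation, O-Boc, borane reduction).
Key event: anionic unmasking of the o-quinone methide from 11 and its conjugate arylation by C4-metalated 6, a biomimetic cross-coupling of two gigantol units that fixes both attachment sites and frees the ring A phenol; acid then removes the three MOM groups.
Stereochemistry: the target is achiral, with no stereocentre and no stereogenic double bond, so none has to be set.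

Key step: step 7

Remark: 2-methoxy-4-vinylphenol (1) and 3-bromo-5-methoxyphenol (3) are taken as purchased; no SMILES needs a stereodescriptor except that fallback compound F2 is racemic.

**Route**

Step 1
Reactants: 1 2-methoxy-4-vinylphenol
Product: 2 4-ethenyl-2-methoxy-1-(methoxymethoxy)benzene
Conditions: NaH, MOMCl, THF, 0 °C → rt
Reagents that add atoms: chloromethyl methyl ether, COCCl
Why: The sodium phenoxide is O-alkylated by the reactive α-chloro ether (Williamson-type MOM protection) under basic conditions that do not polymerise the styrene.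

Step 2
Reactants: 2 4-ethenyl-2-methoxy-1-(methoxymethoxy)benzene; 3 3-bromo-5-methoxyphenol
Product: 5 3-methoxy-5-[2-(3-methoxy-4-(methoxymethoxy)phenyl)ethyl]phenol (mono-MOM gigantol), via B-alkyl-9-BBN adduct 4 (not isolated)
Conditions: 9-BBN, THF, 0 °C → rt; then 3, PdCl2(dppf) (cat.), aq. NaOH, THF, 65 °C
Reagents that add atoms: none
Why: 9-BBN adds anti-Markovnikov to the styrene to give primary alkylborane 4, which should undergo B-alkyl Suzuki–Miyaura coupling with the aryl bromide of 3 (present as its phenoxide), the MOM acetal and methyl ethers being inert to base and Pd(0).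

Step 3
Reactants: 5 3-methoxy-5-[2-(3-methoxy-4-(methoxymethoxy)phenyl)ethyl]phenol
Product: 6 1-methoxy-3-(methoxymethoxy)-5-[2-(3-methoxy-4-(methoxymethoxy)phenyl)ethyl]benzene (bis-MOM gigantol)
Conditions: NaH, MOMCl, THF, 0 °C → rt
Reagents that add atoms: chloromethyl methyl ether, COCCl
Why: MOM protection of the remaining phenol (Williamson-type O-alkylation) installs the second directing group needed for the later ortho-metalation.

Step 4
Reactants: 5 3-methoxy-5-[2-(3-methoxy-4-(methoxymethoxy)phenyl)ethyl]phenol
Product: 8 2-hydroxy-4-methoxy-6-[2-(3-methoxy-4-(methoxymethoxy)phenyl)ethyl]benzaldehyde, via chloromagnesium hydroxymethylphenoxide 7 (not isolated)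
Conditions: MgCl2, Et3N, (CH2O)n, MeCN, 80 °C; aq. NH4Cl work-up
Reagents that add atoms: paraformaldehyde (formaldehyde), C=O
Why: In the Casiraghi–Skattebøl ortho-formylation the magnesium phenoxide delivers formaldehyde to an ortho carbon through a chelate, hydroxymethyl intermediate 7 is oxidised by a second formaldehyde in an Oppenauer-type hydride transfer, and of the two ortho sites the one para to OMe (between OH and the chain) should be favoured, as in orcinol-type substitutions that avoid the carbon between two oxygens.

Step 5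
Reactants: 8 2-hydroxy-4-methoxy-6-[2-(3-methoxy-4-(methoxymethoxy)phenyl)ethyl]benzaldehyde
Product: 9 tert-butyl 2-formyl-5-methoxy-3-[2-(3-methoxy-4-(methoxymethoxy)phenyl)ethyl]phenyl carbonate
Conditions: Boc2O, i-Pr2NEt, DMAP (cat.), THF, 0 °C → rt
Reagents that add atoms: di-tert-butyl dicarbonate, CC(C)(C)OC(=O)OC(=O)OC(C)(C)C
Why: DMAP-catalysed O-tert-butoxycarbonylation of the salicylaldehyde phenol installs the carbonate that will later migrate and leave to unmask the quinone methide.

Step 6
Reactants: 9 tert-butyl 2-formyl-5-methoxy-3-[2-(3-methoxy-4-(methoxymethoxy)phenyl)ethyl]phenyl carbonate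
Product: 11 tert-butyl 2-(hydroxymethyl)-5-methoxy-3-[2-(3-methoxy-4-(methoxymethoxy)phenyl)ethyl]phenyl carbonate, via alkoxyborane 10 (not isolated)
Conditions: BH3·THF, THF, 0 °C; then pH 7 buffer
Reagents that add atoms: none
Why: Borane reduces the aldehyde through neutral alkoxyborane 10 and not through a free alkoxide, so the ortho carbonate should neither migrate nor release the quinone methide early, and carbonate and MOM acetal are inert to BH3 at 0 °C.

Step 7
Reactants: 6 1-methoxy-3-(methoxymethoxy)-5-[2-(3-methoxy-4-(methoxymethoxy)phenyl)ethyl]benzene; 11 tert-butyl 2-(hydroxymethyl)-5-methoxy-3-[2-(3-methoxy-4-(methoxymethoxy)phenyl)ethyl]phenyl carbonate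
Product: 16 5-methoxy-2-[[2-methoxy-6-(methoxymethoxy)-4-[2-(3-methoxy-4-(methoxymethoxy)phenyl)ethyl]phenyl]methyl]-3-[2-(3-methoxy-4-(methoxymethoxy)phenyl)ethyl]phenol, via aryllithium 12 (not isolated), via arylmagnesium bromide 13 (not isolated), via Boc-shifted magnesium phenoxide 14 (not isolated), via o-quinone methide 15 (not isolated)
Conditions: 6 (2.2 equiv), n-BuLi (2.1 equiv), THF, 0 °C; MgBr2·OEt2, −78 → 0 °C; then 11 (1.0 equiv), THF, −78 °C → rt; aq. NH4Cl
Reagents that add atoms: none
Why: n-BuLi removes the one ring proton of 6 that is flanked by OMOM and OMe (cooperative directed ortho-metalation, 12) and MgBr2 gives Grignard reagent 13; one equivalent of 13 deprotonates the benzylic OH of 11 (returning 6), the magnesium alkoxide takes over the Boc group through a six-membered transition state to give phenoxide 14, this expels tert-butyl carbonate to form o-quinone methide 15, and a second equivalent of 13 adds to the exocyclic CH2 with rearomatisation to forge the CH2–aryl bond. The closest known reaction type is the anionic generation of o-quinone methides from o-OBoc benzyl alcohols with 1,4-trapping by Grignard reagents, used here as the laboratory counterpart of the presumed biosynthetic attack of one gigantol on the o-quinone methide of another. No ring is closed and no stereocentre is formed. The step needs site selectivity on both rings: on ring A only the CH2 ortho to the carbonate oxygen can become the methide carbon, and on ring B the carbon–magnesium bond fixes attack at the carbon between the two oxygens, overriding the preference of a free phenol for the positions next to the chain. Self-condensation of 15 should be held back by keeping 13 in excess at low temperature, and the MOM acetals, aryl methyl ethers and benzylic CH2 groups are inert to the organometallics under these conditions.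

Step 8
Reactants: 16 5-methoxy-2-[[2-methoxy-6-(methoxymethoxy)-4-[2-(3-methoxy-4-(methoxymethoxy)phenyl)ethyl]phenyl]methyl]-3-[2-(3-methoxy-4-(methoxymethoxy)phenyl)ethyl]phenol
Product: 17 2-[[2-hydroxy-6-methoxy-4-[2-(4-hydroxy-3-methoxyphenyl)ethyl]phenyl]methyl]-3-[2-(4-hydroxy-3-methoxyphenyl)ethyl]-5-methoxyphenol (CNP0079001.0)
Conditions: HCl, MeOH, 40 °C
Reagents that add atoms: none
Why: Acid-catalysed transacetalisation of the three aryl MOM ethers to methanol should release the phenols, while the aryl methyl ethers and the diarylmethane are stable to dilute methanolic HCl and methanol traps the formaldehyde equivalent.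

**Compound list**

1 | 2-methoxy-4-vinylphenol (4-vinylguaiacol) | COc1cc(C=C)ccc1O | starting material
2 | 4-ethenyl-2-methoxy-1-(methoxymethoxy)benzene | COCOc1ccc(C=C)cc1OC | intermediate
3 | 3-bromo-5-methoxyphenol | COc1cc(O)cc(Br)c1 | starting material
4 | 9-[2-(3-methoxy-4-(methoxymethoxy)phenyl)ethyl]-9-borabicyclo[3.3.1]nonane | COCOc1ccc(CCB2C3CCCC2CCC3)cc1OC | intermediate (not isolated)
5 | 3-methoxy-5-[2-(3-methoxy-4-(methoxymethoxy)phenyl)ethyl]phenol | COCOc1ccc(CCc2cc(O)cc(OC)c2)cc1OC | intermediate
6 | 1-methoxy-3-(methoxymethoxy)-5-[2-(3-methoxy-4-(methoxymethoxy)phenyl)ethyl]benzene | COCOc1ccc(CCc2cc(OCOC)cc(OC)c2)cc1OC | intermediate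
7 | chloromagnesium 2-(hydroxymethyl)-5-methoxy-3-[2-(3-methoxy-4-(methoxymethoxy)phenyl)ethyl]phenoxide | COCOc1ccc(CCc2cc(OC)cc(O[Mg]Cl)c2CO)cc1OC | intermediate (not isolated)
8 | 2-hydroxy-4-methoxy-6-[2-(3-methoxy-4-(methoxymethoxy)phenyl)ethyl]benzaldehyde | COCOc1ccc(CCc2cc(OC)cc(O)c2C=O)cc1OC | intermediate
9 | tert-butyl 2-formyl-5-methoxy-3-[2-(3-methoxy-4-(methoxymethoxy)phenyl)ethyl]phenyl carbonate | COCOc1ccc(CCc2cc(OC)cc(OC(=O)OC(C)(C)C)c2C=O)cc1OC | intermediate
10 | [2-(tert-butoxycarbonyloxy)-4-methoxy-6-[2-(3-methoxy-4-(methoxymethoxy)phenyl)ethyl]benzyloxy]borane | COCOc1ccc(CCc2cc(OC)cc(OC(=O)OC(C)(C)C)c2COB)cc1OC | intermediate (not isolated)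
11 | tert-butyl 2-(hydroxymethyl)-5-methoxy-3-[2-(3-methoxy-4-(methoxymethoxy)phenyl)ethyl]phenyl carbonate | COCOc1ccc(CCc2cc(OC)cc(OC(=O)OC(C)(C)C)c2CO)cc1OC | intermediate
12 | [2-methoxy-6-(methoxymethoxy)-4-[2-(3-methoxy-4-(methoxymethoxy)phenyl)ethyl]phenyl]lithium | COCOc1ccc(CCc2cc(OC)c([Li])c(OCOC)c2)cc1OC | intermediate (not isolated)
13 | bromo[2-methoxy-6-(methoxymethoxy)-4-[2-(3-methoxy-4-(methoxymethoxy)phenyl)ethyl]phenyl]magnesium | COCOc1ccc(CCc2cc(OC)c([Mg]Br)c(OCOC)c2)cc1OC | intermediate (not isolated)
14 | bromomagnesium 2-[(tert-butoxycarbonyloxy)methyl]-5-methoxy-3-[2-(3-methoxy-4-(methoxymethoxy)phenyl)ethyl]phenoxide | COCOc1ccc(CCc2cc(OC)cc(O[Mg]Br)c2COC(=O)OC(C)(C)C)cc1OC | intermediate (not isolated)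
15 | 3-methoxy-6-methylidene-5-[2-(3-methoxy-4-(methoxymethoxy)phenyl)ethyl]cyclohexa-2,4-dien-1-one | C=C1C(=O)C=C(OC)C=C1CCc1ccc(OCOC)c(OC)c1 | intermediate (not isolated)
16 | 5-methoxy-2-[[2-methoxy-6-(methoxymethoxy)-4-[2-(3-methoxy-4-(methoxymethoxy)phenyl)ethyl]phenyl]methyl]-3-[2-(3-methoxy-4-(methoxymethoxy)phenyl)ethyl]phenol | COCOc1ccc(CCc2cc(OC)cc(O)c2Cc2c(OCOC)cc(CCc3ccc(OCOC)c(OC)c3)cc2OC)cc1OC | intermediate
17 | 2-[[2-hydroxy-6-methoxy-4-[2-(4-hydroxy-3-methoxyphenyl)ethyl]phenyl]methyl]-3-[2-(4-hydroxy-3-methoxyphenyl)ethyl]-5-methoxyphenol (CNP0079001.0) | COc1cc(O)c(Cc2c(O)cc(CCc3ccc(O)c(OC)c3)cc2OC)c(CCc2ccc(O)c(OC)c2)c1 | target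

**Totals and risks**

Total step count: 8. Longest linear sequence: 7 steps (steps 1, 2, 4, 5, 6, 7, 8; 1 → 2 → 5 → 8 → 9 → 11 → 16 → 17).

Steps most likely to fail:

Step 7. The conjugate addition of the doubly ortho-substituted aryl nucleophile may be slow, so that the quinone methide self-condenses, or metalation may occur at a wrong site. Fallback: the bond is made by carbonyl addition and ionic hydrogenation instead. It sets out from 8 (and 6): 8 is protected with NaH/MOMCl in DMF to give 4-methoxy-2-(methoxymethoxy)-6-[2-(3-methoxy-4-(methoxymethoxy)phenyl)ethyl]benzaldehyde F1. Aryllithium 12, made from 6 and n-BuLi as in step 7, is added at −78 °C to give racemic [4-methoxy-2-(methoxymethoxy)-6-[2-(3-methoxy-4-(methoxymethoxy)phenyl)ethyl]phenyl][2-methoxy-6-(methoxymethoxy)-4-[2-(3-methoxy-4-(methoxymethoxy)phenyl)ethyl]phenyl]methanol F2. Et3SiH/CF3CO2H in CH2Cl2 (0 °C → rt) should then reduce the doubly activated benzylic cation and cleave the four MOM groups in the same operation, which comes back to the route at 17.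

Step 4. Site selectivity between the two positions ortho to the phenol may be poor, with attack between OH and OMe instead of between OH and the chain. Fallback: the regiochemistry is bought in with the aryl halide. It sets out from 4 (made from 2 as in step 2). Commercial 2-bromo-4,6-dimethoxybenzaldehyde (COc1cc(OC)c(C=O)c(Br)c1) is mono-demethylated at the methoxy group ortho to the formyl group with BCl3 (CH2Cl2, −78 → 0 °C, chelation control) to give 2-bromo-6-hydroxy-4-methoxybenzaldehyde F3. F3 is coupled with alkylborane 4 (PdCl2(dppf), K3PO4, DMF/THF, 60 °C), which comes back to the route at 8.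

Step 6. The carbonate may migrate to the newly formed benzylic oxygen during reduction or work-up, which would unmask the quinone methide early and lead to over-reduction or self-condensation. Fallback: the reduction is moved ahead of the carbonate installation. It sets out from 8: NaBH4 (MeOH, 0 °C) reduces the free salicylaldehyde to 2-(hydroxymethyl)-5-methoxy-3-[2-(3-methoxy-4-(methoxymethoxy)phenyl)ethyl]phenol F4. The more acidic phenol is then carbonylated selectively (Boc2O 1.0 equiv, K2CO3, acetone, 0 °C, no DMAP), which comes back to the route at 11.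

**Further compounds**

F1 | step 7 | 4-methoxy-2-(methoxymethoxy)-6-[2-(3-methoxy-4-(methoxymethoxy)phenyl)ethyl]benzaldehyde | COCOc1ccc(CCc2cc(OC)cc(OCOC)c2C=O)cc1OC
F2 | step 7 | [4-methoxy-2-(methoxymethoxy)-6-[2-(3-methoxy-4-(methoxymethoxy)phenyl)ethyl]phenyl][2-methoxy-6-(methoxymethoxy)-4-[2-(3-methoxy-4-(methoxymethoxy)phenyl)ethyl]phenyl]methanol (racemic) | COCOc1ccc(CCc2cc(OC)cc(OCOC)c2C(O)c2c(OCOC)cc(CCc3ccc(OCOC)c(OC)c3)cc2OC)cc1OC
F3 | step 4 | 2-bromo-6-hydroxy-4-methoxybenzaldehyde | COc1cc(O)c(C=O)c(Br)c1
F4 | step 6 | 2-(hydroxymethyl)-5-methoxy-3-[2-(3-methoxy-4-(methoxymethoxy)phenyl)ethyl]phenol | COCOc1ccc(CCc2cc(OC)cc(O)c2CO)cc1OC
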